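**Plan**
Feature: in ring B, C4 is a benzylic CH2 bonded to ring A (at C4a). C3 carries a one-carbon arm (CH2OMe) that can be held at the ester level, so an oxygen lent to C4 makes C3–C4 the inner bond of a β-keto ester.
Cuts, in retrosynthetic order: O–CH3 and the oxidation level of the C3 arm, C3–H, C4–O, then C3–C4 (ring B, Dieckmann). After that come C4–C4a (carbonylation of an aryl bromide), C2–C3 (imide enolate alkylation) and C1–ring C (aryl copper 1,4-addition).
Forward: rings A and C are bought. The chain C1–C2–C3 is grown out from ring A on a cinnamoyl imide, C4 is put on ring A as a methyl ester, and ring B, the only ring made, closes at C3–C4.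
Stereochemistry: one (R)-4-benzyloxazolidin-2-one sets C1 (face of the 1,4-addition) and C2 (face of the alkylation), so that the aryl group and the C2 arm end up cis on ring B.
C3 stays sp2 from the ring closure until the hydrogenation, which adds hydrogen to the face left open by that cis pair and gives the all-cis target.

Key step: step 8

Remark: the stereodescriptors of the target decode to (1S,2S,3R), with the C1 aryl group and both CH2OMe arms on one face of ring B; target numbering (C1–C4, C4a, C8a) is used for the corresponding atoms of all intermediates in the Why lines.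

Step 1
Reactants: 1 2-bromo-4,5-dimethoxybenzaldehyde; 2 malonic acid
Product: 3 (2E)-3-(2-bromo-4,5-dimethoxyphenyl)prop-2-enoic acid
Conditions: pyridine, piperidine (cat.), 100 °C
Reagents that add atoms: none
Why: Knoevenagel condensation in the Doebner modification, in which the aldehyde condenses with malonic acid and decarboxylative elimination gives the E cinnamic acid that holds C1, C2 and the carbon of the C2 arm.

Step 2
Reactants: 3 (2E)-3-(2-bromo-4,5-dimethoxyphenyl)prop-2-enoic acid; 4 (R)-4-benzyl-1,3-oxazolidin-2-one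
Product: 6 (4R)-4-benzyl-3-[(2E)-3-(2-bromo-4,5-dimethoxyphenyl)prop-2-enoyl]-1,3-oxazolidin-2-one, via mixed pivalic anhydride 5 (not isolated)
Conditions: t-BuCOCl, Et3N, THF, −20 °C; then LiCl, 4, −20 °C to rt
Reagents that add atoms: pivaloyl chloride, CC(C)(C)C(=O)Cl (its atoms stay only in intermediate 5)
Why: N-acylation of an oxazolidinone through a mixed anhydride, where the tert-butyl group steers attack to the cinnamoyl carbonyl and LiCl lets Et3N serve as base, so no strong base meets the Michael acceptor.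

Step 3
Reactants: 6 (4R)-4-benzyl-3-[(2E)-3-(2-bromo-4,5-dimethoxyphenyl)prop-2-enoyl]-1,3-oxazolidin-2-one; 7 4-bromo-1,2-dimethoxybenzene
Product: 10 (4R)-4-benzyl-3-[(3S)-3-(2-bromo-4,5-dimethoxyphenyl)-3-(3,4-dimethoxyphenyl)propanoyl]-1,3-oxazolidin-2-one, via 3,4-dimethoxyphenylmagnesium bromide 8 (not isolated), via 3,4-dimethoxyphenylcopper 9 (not isolated)
Conditions: 7, Mg, THF, 40 °C; CuBr·SMe2 (1 equiv per 8), THF/Me2S, −40 °C; then 6, −40 to −10 °C
Reagents that add atoms: magnesium, [Mg] (stays only in intermediate 8); CuBr·SMe2, Br[Cu].CSC (copper stays only in intermediate 9)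
Why: Copper-mediated 1,4-addition of an aryl Grignard reagent to an N-enoyl oxazolidinone, in which the magnesium salt chelates both imide carbonyls, the enoyl group lies s-cis, the benzyl group screens one face of C1 and ring C is delivered to the other, which with ring A in the acceptor gives the (S) centre at C1.

Step 4
Reactants: 10 (4R)-4-benzyl-3-[(3S)-3-(2-bromo-4,5-dimethoxyphenyl)-3-(3,4-dimethoxyphenyl)propanoyl]-1,3-oxazolidin-2-one; 11 tert-butyl bromoacetate
Product: 13 tert-butyl (3R,4S)-3-{[(4R)-4-benzyl-2-oxo-1,3-oxazolidin-3-yl]carbonyl}-4-(2-bromo-4,5-dimethoxyphenyl)-4-(3,4-dimethoxyphenyl)butanoate, via sodium Z-enolate 12 (not isolated)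
Conditions: NaN(SiMe3)2, THF, −78 °C; then 11, −78 to −40 °C
Reagents that add atoms: NaN(SiMe3)2, C[Si](C)(C)[N-][Si](C)(C)C.[Na+] (sodium stays only in intermediate 12)
Why: Evans asymmetric alkylation, in which the chelated Z enolate 12 takes the reactive α-bromo ester on the face away from the benzyl group, forming C2–C3 and setting C2 so that the C1 aryl group and the future C2 arm become cis on ring B, while in the A(1,3)-favoured rotamer the bulkier bromoaryl ring lies on the face the auxiliary already blocks.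

Step 5
Reactants: 13 tert-butyl (3R,4S)-3-{[(4R)-4-benzyl-2-oxo-1,3-oxazolidin-3-yl]carbonyl}-4-(2-bromo-4,5-dimethoxyphenyl)-4-(3,4-dimethoxyphenyl)butanoate
Product: 14 tert-butyl (3R,4S)-4-(2-bromo-4,5-dimethoxyphenyl)-4-(3,4-dimethoxyphenyl)-3-(hydroxymethyl)butanoate
Conditions: LiBH4, H2O (1 equiv), Et2O/THF, 0 °C
Reagents that add atoms: none
Why: Reductive removal of the auxiliary by LiBH4 reduction of an N-acyl oxazolidinone, since the imide carbonyl is far more electrophilic than the tert-butyl ester, the aryl bromide is inert, C2 is not enolised, and a cold neutral work-up keeps the γ-hydroxy ester from lactonising.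

Step 6
Reactants: 14 tert-butyl (3R,4S)-4-(2-bromo-4,5-dimethoxyphenyl)-4-(3,4-dimethoxyphenyl)-3-(hydroxymethyl)butanoate
Product: 15 tert-butyl (3R,4S)-4-(2-bromo-4,5-dimethoxyphenyl)-4-(3,4-dimethoxyphenyl)-3-(methoxymethyl)butanoate
Conditions: Me3OBF4, 1,8-bis(dimethylamino)naphthalene, 4 Å MS, CH2Cl2, rt
Reagents that add atoms: trimethyloxonium tetrafluoroborate, C[O+](C)C.F[B-](F)(F)F
Why: O-alkylation of an alcohol with Meerwein's salt buffered by a non-nucleophilic base, preferred here to a Williamson reaction because no free alkoxide arises that could close onto the tert-butyl ester to a γ-butyrolactone.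

Step 7
Reactants: 15 tert-butyl (3R,4S)-4-(2-bromo-4,5-dimethoxyphenyl)-4-(3,4-dimethoxyphenyl)-3-(methoxymethyl)butanoate
Product: 16 methyl 2-[(1S,2R)-4-tert-butoxy-1-(3,4-dimethoxyphenyl)-2-(methoxymethyl)-4-oxobutyl]-4,5-dimethoxybenzoate
Conditions: Pd(OAc)2 (5 mol %), Xantphos, CO (1 atm), Et3N, MeOH/toluene, 80 °C
Reagents that add atoms: carbon monoxide, [C-]#[O+]; methanol, CO
Why: Palladium-catalysed alkoxycarbonylation of an aryl bromide, in which zerovalent palladium formed in situ inserts into C–Br, CO insertion gives the acylpalladium species and methanol releases the benzoate, the wide-bite-angle ligand permitting a low CO pressure that does not choke oxidative addition at this hindered electron-rich position, so that C4 is placed on ring A.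

Step 8
Reactants: 16 methyl 2-[(1S,2R)-4-tert-butoxy-1-(3,4-dimethoxyphenyl)-2-(methoxymethyl)-4-oxobutyl]-4,5-dimethoxybenzoate
Product: 18 tert-butyl (3S,4S)-4-(3,4-dimethoxyphenyl)-1-hydroxy-6,7-dimethoxy-3-(methoxymethyl)-3,4-dihydronaphthalene-2-carboxylate (enol form), via lithium ester enolate 17 (not isolated)
Conditions: LiN(SiMe3)2 (2.2 equiv), THF, −78 to 0 °C
Reagents that add atoms: LiN(SiMe3)2, C[Si](C)(C)[N-][Si](C)(C)C.[Li+] (lithium stays only in intermediate 17)
Why: The amide base takes one of the C3 protons next to the tert-butyl ester, enolate 17 adds to the methyl ester carbonyl on ring A (the future C4), and collapse of the tetrahedral adduct with loss of methoxide forms C3–C4. This is a Dieckmann condensation (intramolecular Claisen condensation) of an aliphatic ester enolate onto an aromatic ester, the usual entry to 1-oxotetralin-2-carboxylates. Ring B closes in the 6-(enolexo)-exo-trig mode. No stereocentre is created, because C3 ends sp2 in the hydrogen-bonded enol, and C1 and C2 are carried through as spectators. The selectivity needed is one enolisation site and one acceptor: the benzoate has no α-hydrogen, the bulky tert-butyl ester is a poor acceptor, and the only other weakly acidic site, the diarylmethine C1–H ortho to the benzoate, is tertiary, crowded and deactivated by the para methoxy group of ring A, so a silylamide base at low temperature should leave it alone. The second equivalent of base turns 18 into its chelated enolate, which pulls the equilibrium over and takes away the ketone as an acidifying group for C1–H.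

Step 9
Reactants: 18 tert-butyl (3S,4S)-4-(3,4-dimethoxyphenyl)-1-hydroxy-6,7-dimethoxy-3-(methoxymethyl)-3,4-dihydronaphthalene-2-carboxylate
Product: 19 tert-butyl (3S,4S)-4-(3,4-dimethoxyphenyl)-6,7-dimethoxy-3-(methoxymethyl)-1-[(trifluoromethyl)sulfonyloxy]-3,4-dihydronaphthalene-2-carboxylate
Conditions: Tf2O, i-Pr2NEt, CH2Cl2, −78 to 0 °C
Reagents that add atoms: trifluoromethanesulfonic anhydride, O=S(=O)(OS(=O)(=O)C(F)(F)F)C(F)(F)F
Why: O-sulfonylation of an enolised cyclic β-keto ester to its vinyl triflate, where the ring fixes the alkene geometry, the hindered amine touches neither C1 nor C2, and the C4 oxygen becomes a leaving group for palladium.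

Step 10
Reactants: 19 tert-butyl (3S,4S)-4-(3,4-dimethoxyphenyl)-6,7-dimethoxy-3-(methoxymethyl)-1-[(trifluoromethyl)sulfonyloxy]-3,4-dihydronaphthalene-2-carboxylate
Product: 20 tert-butyl (3S,4S)-4-(3,4-dimethoxyphenyl)-6,7-dimethoxy-3-(methoxymethyl)-3,4-dihydronaphthalene-2-carboxylate
Conditions: Pd(OAc)2 (5 mol %), PPh3, HCO2H, Et3N, DMF, 60 °C
Reagents that add atoms: none
Why: Palladium-catalysed formate hydrogenolysis of a vinyl triflate, in which oxidative addition to zerovalent palladium, exchange of triflate for formate, loss of CO2 and reductive elimination replace C4–O by C4–H while the C3=C4 enoate, the buffered tert-butyl ester and both stereocentres stay as they are.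

Step 11
Reactants: 20 tert-butyl (3S,4S)-4-(3,4-dimethoxyphenyl)-6,7-dimethoxy-3-(methoxymethyl)-3,4-dihydronaphthalene-2-carboxylate
Product: 21 tert-butyl (2R,3S,4S)-4-(3,4-dimethoxyphenyl)-6,7-dimethoxy-3-(methoxymethyl)-1,2,3,4-tetrahydronaphthalene-2-carboxylate (all-cis)
Conditions: H2 (4 bar), Pd/C (10 wt %), EtOAc, rt
Reagents that add atoms: none
Why: Heterogeneous syn hydrogenation of a trisubstituted styrenyl enoate, in which the C1 aryl group and the C2 CH2OMe arm both stand on one face of the half-chair, so the alkene meets the metal surface with the other face, the new C3–H enters anti to them and the ester is turned onto their side to set C3.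

Step 12
Reactants: 21 tert-butyl (2R,3S,4S)-4-(3,4-dimethoxyphenyl)-6,7-dimethoxy-3-(methoxymethyl)-1,2,3,4-tetrahydronaphthalene-2-carboxylate
Product: 22 [(2R,3S,4S)-4-(3,4-dimethoxyphenyl)-6,7-dimethoxy-3-(methoxymethyl)-1,2,3,4-tetrahydronaphthalen-2-yl]methanol
Conditions: LiAlH4, THF, 0 °C to rt
Reagents that add atoms: none
Why: LiAlH4 reduction of an ester to the primary alcohol, where hydride addition outruns enolisation so that the contra-thermodynamic C3 configuration is kept, and the ethers are inert.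

Step 13
Reactants: 22 [(2R,3S,4S)-4-(3,4-dimethoxyphenyl)-6,7-dimethoxy-3-(methoxymethyl)-1,2,3,4-tetrahydronaphthalen-2-yl]methanol
Product: 23 (1S,2S,3R)-1-(3,4-dimethoxyphenyl)-6,7-dimethoxy-2,3-bis(methoxymethyl)-1,2,3,4-tetrahydronaphthalene
Conditions: NaH, MeI, THF, 0 °C to rt
Reagents that add atoms: iodomethane, CI
Why: Williamson ether synthesis on an unhindered primary alkoxide, safe at this stage because no carbonyl group is left that could be attacked or could render a stereocentre acidic.

**Compound list**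
1 | 2-bromo-4,5-dimethoxybenzaldehyde | COc1cc(Br)c(C=O)cc1OC | starting material
2 | malonic acid | OC(=O)CC(=O)O | starting material
3 | (2E)-3-(2-bromo-4,5-dimethoxyphenyl)prop-2-enoic acid | COc1cc(Br)c(/C=C/C(=O)O)cc1OC | intermediate
4 | (R)-4-benzyl-1,3-oxazolidin-2-one | O=C1N[C@H](Cc2ccccc2)CO1 | starting material
5 | (2E)-3-(2-bromo-4,5-dimethoxyphenyl)prop-2-enoic 2,2-dimethylpropanoic anhydride (not isolated) | COc1cc(Br)c(/C=C/C(=O)OC(=O)C(C)(C)C)cc1OC | intermediate
6 | (4R)-4-benzyl-3-[(2E)-3-(2-bromo-4,5-dimethoxyphenyl)prop-2-enoyl]-1,3-oxazolidin-2-one | COc1cc(Br)c(/C=C/C(=O)N2[C@H](Cc3ccccc3)COC2=O)cc1OC | intermediate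
7 | 4-bromo-1,2-dimethoxybenzene | COc1ccc(Br)cc1OC | starting material
8 | 3,4-dimethoxyphenylmagnesium bromide (not isolated) | COc1ccc([Mg]Br)cc1OC | intermediate
9 | 3,4-dimethoxyphenylcopper, present as its MgBr2 complex (not isolated) | COc1ccc([Cu])cc1OC | intermediate
10 | (4R)-4-benzyl-3-[(3S)-3-(2-bromo-4,5-dimethoxyphenyl)-3-(3,4-dimethoxyphenyl)propanoyl]-1,3-oxazolidin-2-one | COc1cc(Br)c(cc1OC)[C@H](c1ccc(OC)c(OC)c1)CC(=O)N1[C@H](Cc2ccccc2)COC1=O | intermediate
11 | tert-butyl bromoacetate | CC(C)(C)OC(=O)CBr | starting material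
12 | sodium (1Z,3S)-1-[(4R)-4-benzyl-2-oxo-1,3-oxazolidin-3-yl]-3-(2-bromo-4,5-dimethoxyphenyl)-3-(3,4-dimethoxyphenyl)prop-1-en-1-olate (not isolated) | COc1cc(Br)c(cc1OC)[C@H](c1ccc(OC)c(OC)c1)/C=C(\[O-])N1[C@H](Cc2ccccc2)COC1=O.[Na+] | intermediate
13 | tert-butyl (3R,4S)-3-{[(4R)-4-benzyl-2-oxo-1,3-oxazolidin-3-yl]carbonyl}-4-(2-bromo-4,5-dimethoxyphenyl)-4-(3,4-dimethoxyphenyl)butanoate | COc1cc(Br)c(cc1OC)[C@H](c1ccc(OC)c(OC)c1)[C@@H](CC(=O)OC(C)(C)C)C(=O)N1[C@H](Cc2ccccc2)COC1=O | intermediate
14 | tert-butyl (3R,4S)-4-(2-bromo-4,5-dimethoxyphenyl)-4-(3,4-dimethoxyphenyl)-3-(hydroxymethyl)butanoate | COc1cc(Br)c(cc1OC)[C@H](c1ccc(OC)c(OC)c1)[C@@H](CC(=O)OC(C)(C)C)CO | intermediate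
15 | tert-butyl (3R,4S)-4-(2-bromo-4,5-dimethoxyphenyl)-4-(3,4-dimethoxyphenyl)-3-(methoxymethyl)butanoate | COc1cc(Br)c(cc1OC)[C@H](c1ccc(OC)c(OC)c1)[C@@H](CC(=O)OC(C)(C)C)COC | intermediate
16 | methyl 2-[(1S,2R)-4-tert-butoxy-1-(3,4-dimethoxyphenyl)-2-(methoxymethyl)-4-oxobutyl]-4,5-dimethoxybenzoate | COC(=O)c1cc(OC)c(OC)cc1[C@H](c1ccc(OC)c(OC)c1)[C@@H](CC(=O)OC(C)(C)C)COC | intermediate
17 | lithium enolate of 16, deprotonated at C3 next to the tert-butyl ester, C1 and C2 unchanged (not isolated) | COC(=O)c1cc(OC)c(OC)cc1[C@H](c1ccc(OC)c(OC)c1)[C@@H](C=C([O-])OC(C)(C)C)COC.[Li+] | intermediate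
18 | tert-butyl (3S,4S)-4-(3,4-dimethoxyphenyl)-1-hydroxy-6,7-dimethoxy-3-(methoxymethyl)-3,4-dihydronaphthalene-2-carboxylate (enol form, aryl and CH2OMe cis) | CC(C)(C)OC(=O)C1=C(O)c2cc(OC)c(OC)cc2[C@H](c2ccc(OC)c(OC)c2)[C@@H]1COC | intermediate
19 | tert-butyl (3S,4S)-4-(3,4-dimethoxyphenyl)-6,7-dimethoxy-3-(methoxymethyl)-1-[(trifluoromethyl)sulfonyloxy]-3,4-dihydronaphthalene-2-carboxylate | CC(C)(C)OC(=O)C1=C(OS(=O)(=O)C(F)(F)F)c2cc(OC)c(OC)cc2[C@H](c2ccc(OC)c(OC)c2)[C@@H]1COC | intermediate
20 | tert-butyl (3S,4S)-4-(3,4-dimethoxyphenyl)-6,7-dimethoxy-3-(methoxymethyl)-3,4-dihydronaphthalene-2-carboxylate | CC(C)(C)OC(=O)C1=Cc2cc(OC)c(OC)cc2[C@H](c2ccc(OC)c(OC)c2)[C@@H]1COC | intermediate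
21 | tert-butyl (2R,3S,4S)-4-(3,4-dimethoxyphenyl)-6,7-dimethoxy-3-(methoxymethyl)-1,2,3,4-tetrahydronaphthalene-2-carboxylate (all-cis) | CC(C)(C)OC(=O)[C@@H]1Cc2cc(OC)c(OC)cc2[C@H](c2ccc(OC)c(OC)c2)[C@@H]1COC | intermediate
22 | [(2R,3S,4S)-4-(3,4-dimethoxyphenyl)-6,7-dimethoxy-3-(methoxymethyl)-1,2,3,4-tetrahydronaphthalen-2-yl]methanol | OC[C@@H]1Cc2cc(OC)c(OC)cc2[C@H](c2ccc(OC)c(OC)c2)[C@@H]1COC | intermediate
23 | (1S,2S,3R)-1-(3,4-dimethoxyphenyl)-6,7-dimethoxy-2,3-bis(methoxymethyl)-1,2,3,4-tetrahydronaphthalene | COC[C@@H]1Cc2cc(OC)c(OC)cc2[C@H](c2ccc(OC)c(OC)c2)[C@@H]1COC | target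

Total step count: 13. Longest linear sequence: 13 steps (1 to 23).

**Steps most likely to fail**

Step 8 (ring closure).
- **Risk:** the enolate has to reach a carbonyl flanked by the bulky C1 substituent. Proton exchange at the diarylmethine C1–H beside the benzoate could meanwhile erode the C1 configuration, or the condensation could simply stall.
- **Fallback:** the same C3–C4 bond is made at the aldehyde oxidation level, where addition is fast at −78 °C.
- Setting out from 15, reductive carbonylation (Pd(OAc)2, di(1-adamantyl)-n-butylphosphine, CO/H2, TMEDA, toluene, 100 °C) should give tert-butyl (3R,4S)-4-(3,4-dimethoxyphenyl)-4-(2-formyl-4,5-dimethoxyphenyl)-3-(methoxymethyl)butanoate F1.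
- LiN(SiMe3)2 in THF at −78 °C should close F1 by intramolecular aldol addition to tert-butyl (3S,4S)-4-(3,4-dimethoxyphenyl)-1-hydroxy-6,7-dimethoxy-3-(methoxymethyl)-1,2,3,4-tetrahydronaphthalene-2-carboxylate F2. Its two new centres are of no consequence.
- MsCl/Et3N in CH2Cl2 should convert F2 into the corresponding benzylic methanesulfonate F3, and DBU eliminates it to the enoate.
- The route is rejoined at 20, and steps 7 to 10 are bypassed.

Step 11 (C3 hydrogen).
- **Risk:** poor facial discrimination, or slow hydrogen uptake at the hindered trisubstituted alkene that leaves time for double-bond migration on the metal.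
- **Fallback:** the C3 hydrogen is delivered as a proton to a planar enolate instead of from a metal surface.
- Setting out from 20, conjugate reduction with Mg in MeOH should give the saturated ester without regard to face, expected to be rich in the 2,3-trans epimer tert-butyl (2S,3S,4S)-4-(3,4-dimethoxyphenyl)-6,7-dimethoxy-3-(methoxymethyl)-1,2,3,4-tetrahydronaphthalene-2-carboxylate F4.
- LiN(i-Pr)2 in THF converts the whole epimer mixture into the exocyclic lithium ester enolate F5. In F5, allylic strain with the alkoxy groups pushes the C2 arm pseudoaxial.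
- A quench at −78 °C with the bulky proton donor 2,6-di-tert-butyl-4-methylphenol should protonate C3 from the face anti to the C1/C2 groups (kinetic protonation of an exocyclic enolate).
- The route is rejoined at 21.

Step 5 (removal of the auxiliary).
- **Risk:** hydride attack at the ring carbonyl of the auxiliary instead of the crowded exocyclic carbonyl, with opening of the oxazolidinone, or lactonisation of the alkoxide onto the tert-butyl ester.
- **Fallback:** hydrolysis followed by a chemoselective borane reduction.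
- Setting out from 13, LiOH/H2O2 in THF/H2O at 0 °C should give (2R,3S)-3-(2-bromo-4,5-dimethoxyphenyl)-2-(2-tert-butoxy-2-oxoethyl)-3-(3,4-dimethoxyphenyl)propanoic acid F6. Hydroperoxide cleaves the exocyclic acyl group even in hindered imides.
- BH3·THF at 0 °C reduces the free acid in the presence of the tert-butyl ester and the aryl bromide without forming a free alkoxide.
- The route is rejoined at 14.

**Further compounds**
F1 | step 8 | tert-butyl (3R,4S)-4-(3,4-dimethoxyphenyl)-4-(2-formyl-4,5-dimethoxyphenyl)-3-(methoxymethyl)butanoate | COc1cc(C=O)c(cc1OC)[C@H](c1ccc(OC)c(OC)c1)[C@@H](CC(=O)OC(C)(C)C)COC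
F2 | step 8 | tert-butyl (3S,4S)-4-(3,4-dimethoxyphenyl)-1-hydroxy-6,7-dimethoxy-3-(methoxymethyl)-1,2,3,4-tetrahydronaphthalene-2-carboxylate (epimers at the two new centres) | CC(C)(C)OC(=O)C1C(O)c2cc(OC)c(OC)cc2[C@H](c2ccc(OC)c(OC)c2)[C@@H]1COC
F3 | step 8 | tert-butyl (3S,4S)-4-(3,4-dimethoxyphenyl)-6,7-dimethoxy-3-(methoxymethyl)-1-(methylsulfonyloxy)-1,2,3,4-tetrahydronaphthalene-2-carboxylate | CC(C)(C)OC(=O)C1C(OS(C)(=O)=O)c2cc(OC)c(OC)cc2[C@H](c2ccc(OC)c(OC)c2)[C@@H]1COC
F4 | step 11 | tert-butyl (2S,3S,4S)-4-(3,4-dimethoxyphenyl)-6,7-dimethoxy-3-(methoxymethyl)-1,2,3,4-tetrahydronaphthalene-2-carboxylate | CC(C)(C)OC(=O)[C@H]1Cc2cc(OC)c(OC)cc2[C@H](c2ccc(OC)c(OC)c2)[C@@H]1COC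
F5 | step 11 | lithium enolate of 21 and F4 (C3 planar, exocyclic C=C to the ester carbon) | CC(C)(C)OC([O-])=C1Cc2cc(OC)c(OC)cc2[C@H](c2ccc(OC)c(OC)c2)[C@@H]1COC.[Li+]
F6 | step 5 | (2R,3S)-3-(2-bromo-4,5-dimethoxyphenyl)-2-(2-tert-butoxy-2-oxoethyl)-3-(3,4-dimethoxyphenyl)propanoic acid | COc1cc(Br)c(cc1OC)[C@H](c1ccc(OC)c(OC)c1)[C@@H](CC(=O)OC(C)(C)C)C(=O)O
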